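The whole plan hinges on cutting ring A (C4a, C5, C6, C7, C8, C8a) across C4a–C5 and C7–C8. The three carbons C5, C6(OMe) and C7 carry exactly the oxygenation of a methoxymalonyl unit. The other three, C4a, C8a and the prenylated C8, are the α-carbon, the enol-ether carbon and the first side-chain carbon of a dihydropyran-4-one (ring C) in which O1, the C4 ketone and the (S) centre C2 are already in place. One operation, a double C-acylation of that pyranone by methoxymalonyl dichloride, therefore builds the phloroglucinol ring and gives unprotected agrandol directly. The pyranone, (S)-6-(4-methylpent-3-enyl)-2-phenyl-2,3-dihydro-4H-pyran-4-one, is made in three steps from a chiral-pool β-hydroxy ester.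

Key step: step 7

Assumption: the target is the (2S)-flavanone encoded by the SMILES, and flavanone numbering (O1, C2, C3, C4, C4a, C5–C8, C8a) is used for these atoms in every compound; methoxymalonyl dichloride is taken not to be a catalogue item and is made fresh.

Design note: the pyranone is used as the free vinylogous ester and is never enolised, silylated or exposed to a nucleophilic amine around the annulation, because a C3 enol(ate) opens the C2–O1 bond and a nucleophilic amine adds at C8a; the hydroxyl is carried unprotected to keep the approach short.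

Step 1
Reactants: 1 ethyl (S)-3-hydroxy-3-phenylpropanoate
Product: 2 (S)-3-hydroxy-N-methoxy-N-methyl-3-phenylpropanamide
Conditions: MeNHOMe·HCl (1.6 equiv), i-PrMgCl (4 equiv), THF, −20 → 0 °C; aq. NH4Cl
Reagents that add atoms: N,O-dimethylhydroxylamine hydrochloride, CNOC.Cl
Why: Weinreb amide formation by direct aminolysis of the ester with the chloromagnesium amide of N,O-dimethylhydroxylamine; the hydroxyl rides along as its magnesium alkoxide and the carbinol carbon is not involved, so the (S) centre is retained.

Step 2
Reactants: 3 6-methylhept-5-en-2-one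
Product: 5 6-methylhept-5-en-1-yne, via enol phosphate 4 (not isolated)
Conditions: LDA (1.1 equiv), THF, −78 °C; ClP(O)(OEt)2, −78 °C → rt; then LDA (2.3 equiv), −78 °C → rt; H2O; distillation
Reagents that add atoms: none
Why: Negishi methyl ketone-to-alkyne conversion, in which kinetic deprotonation at the methyl group, O-phosphorylation and LDA-induced elimination of the enol phosphate give the terminal alkyne while the remote trisubstituted alkene is inert.

Step 3
Reactants: 2 (S)-3-hydroxy-N-methoxy-N-methyl-3-phenylpropanamide; 5 6-methylhept-5-en-1-yne
Product: 7 (S)-1-hydroxy-9-methyl-1-phenyldec-8-en-4-yn-3-one, via lithium acetylide 6 (not isolated)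
Conditions: 5 (2.6 equiv), n-BuLi (2.5 equiv), THF, −78 °C; then 2, −78 → 0 °C; aq. NH4Cl (excess 5 is recovered)
Reagents that add atoms: none
Why: Weinreb ketone synthesis with a lithium acetylide, in which one equivalent deprotonates the hydroxyl, the next adds to the amide and the chelated tetrahedral intermediate prevents over-addition, so the ynone should form on work-up with the (S) centre unchanged.

Step 4
Reactants: 7 (S)-1-hydroxy-9-methyl-1-phenyldec-8-en-4-yn-3-one
Product: 8 (S)-6-(4-methylpent-3-en-1-yl)-2-phenyl-2,3-dihydro-4H-pyran-4-one
Conditions: Ph3PAuNTf2 (2 mol %), CH2Cl2, rt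
Reagents that add atoms: none
Why: Gold(I)-catalysed 6-endo-dig hydroalkoxylation of a β-hydroxy ynone, in which the hydroxyl attacks the β-carbon of the gold-activated ynone (a polarisation that also disfavours engagement of the distal alkene), and since the carbinol C–O bond is never broken C2 remains (S).

Step 5
Reactants: 9 dimethyl 2-methoxypropanedioate (dimethyl methoxymalonate)
Product: 10 2-methoxypropanedioic acid (methoxymalonic acid)
Conditions: NaOH (2.2 equiv), H2O/MeOH, 0 °C → rt; 2 M HCl to pH 1 at 0 °C; continuous EtOAc extraction; evaporation below 30 °C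
Reagents that add atoms: sodium hydroxide, [Na+].[OH-]
Why: Plain saponification of a malonate diester, with acidification and evaporation in the cold to avoid decarboxylation of the α-alkoxymalonic acid.

Step 6
Reactants: 10 2-methoxypropanedioic acid
Product: 11 2-methoxypropanedioyl dichloride (methoxymalonyl dichloride)
Conditions: (COCl)2 (2.5 equiv), DMF (cat.), CH2Cl2, 0 °C → rt; volatiles removed in the cold; used at once
Reagents that add atoms: oxalyl chloride, O=C(Cl)C(=O)Cl
Why: Acid chloride formation with oxalyl chloride under Vilsmeier (DMF) catalysis, chosen because the by-products are gases and the moisture-sensitive dichloride can be used without purification.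

Step 7
Reactants: 8 (S)-6-(4-methylpent-3-en-1-yl)-2-phenyl-2,3-dihydro-4H-pyran-4-one; 11 2-methoxypropanedioyl dichloride
Product: 14 agrandol [(2S)-5,7-dihydroxy-6-methoxy-8-(3-methylbut-2-en-1-yl)-2-phenylchroman-4-one], via C5-acylated acid chloride 12 (not isolated), via acylketene 13 (not isolated)
Conditions: 11 (1.2 equiv, added over 2 h), 2,6-di-tert-butyl-4-methylpyridine (2.6 equiv), PhMe, 0 → 70 °C; then pH 7 phosphate buffer
Reagents that add atoms: none
Why: Proposed new method: the ring enol ether O1–C8a=C4a is the only ground-state π-nucleophile of 8, so its β-carbon C4a should be acylated by 11 (or by the chlorocarbonyl ketene that 11 gives with the hindered base) to form C4a–C5 (12); loss of HCl then gives acylketene 13, whose side-chain CH2 (C8), now vinylogous to two carbonyls, enolises to the dienylketene C8=C8a–C4a=C5(OH)–C6(OMe)=C7=O. Ring A closes by C7–C8 bond formation, a thermal 6π-electrocyclisation of that dienylketene (in polar terms a 6-(enolendo)-exo-trig C-acylation of the C8 enol carbon), and the cyclohexadienone tautomerises irreversibly to the 5,7-dihydroxy-6-methoxy arene. The closest known reaction types are the double α,α′-C-acylation of enol ethers by malonyl dichloride (Effenberger cyclisation), the [3+3] cyclocondensation of malonyl dichlorides or chlorocarbonyl ketenes with 1,3-C,C-dinucleophiles to phloroglucinols, and the dienylketene electrocyclisation that ends the Danheiser benzannulation. No stereocentre is formed; C2 is a spectator, and because the hindered pyridine only binds HCl and cannot enolise C3 or add to C8a, the E1cB opening of the C2–O1 bond that would racemise it is shut off. The step needs C- over O-acylation and C4a/C8 over C3: C3 is nucleophilic only through the scarce ketone enol, O-acylation at the C4 oxygen is reversible through the acylketene whereas the C–C closure is made irreversible by aromatisation, and trapping of HCl protects the prenyl alkene and the new ortho-prenyl phenol from hydrochlorination and chroman formation.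

Compound list
1 | ethyl (S)-3-hydroxy-3-phenylpropanoate | CCOC(=O)C[C@H](O)c1ccccc1 | starting material
2 | (S)-3-hydroxy-N-methoxy-N-methyl-3-phenylpropanamide | CON(C)C(=O)C[C@H](O)c1ccccc1 | intermediate
3 | 6-methylhept-5-en-2-one | CC(=O)CCC=C(C)C | starting material
4 | diethyl 6-methylhepta-1,5-dien-2-yl phosphate (enol phosphate) | C=C(CCC=C(C)C)OP(=O)(OCC)OCC | intermediate (not isolated)
5 | 6-methylhept-5-en-1-yne | C#CCCC=C(C)C | intermediate
6 | (6-methylhept-5-en-1-yn-1-yl)lithium (lithium acetylide) | [Li]C#CCCC=C(C)C | intermediate (not isolated)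
7 | (S)-1-hydroxy-9-methyl-1-phenyldec-8-en-4-yn-3-one | O=C(C[C@H](O)c1ccccc1)C#CCCC=C(C)C | intermediate
8 | (S)-6-(4-methylpent-3-en-1-yl)-2-phenyl-2,3-dihydro-4H-pyran-4-one | O=C1C[C@@H](c2ccccc2)OC(CCC=C(C)C)=C1 | intermediate
9 | dimethyl 2-methoxypropanedioate | COC(C(=O)OC)C(=O)OC | starting material
10 | 2-methoxypropanedioic acid | COC(C(=O)O)C(=O)O | intermediate
11 | 2-methoxypropanedioyl dichloride | COC(C(=O)Cl)C(=O)Cl | intermediate
12 | (2S)-5-(3-chloro-2-methoxy-3-oxopropanoyl)-6-(4-methylpent-3-en-1-yl)-2-phenyl-2,3-dihydro-4H-pyran-4-one (C5-acylated acid chloride) | O=C1C[C@@H](c2ccccc2)OC(CCC=C(C)C)=C1C(=O)C(OC)C(=O)Cl | intermediate (not isolated)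
13 | (2S)-5-(2-methoxy-3-oxoprop-2-enoyl)-6-(4-methylpent-3-en-1-yl)-2-phenyl-2,3-dihydro-4H-pyran-4-one (acylketene) | O=C1C[C@@H](c2ccccc2)OC(CCC=C(C)C)=C1C(=O)C(OC)=C=O | intermediate (not isolated)
14 | agrandol, (2S)-5,7-dihydroxy-6-methoxy-8-(3-methylbut-2-en-1-yl)-2-phenylchroman-4-one | COc1c(O)c(CC=C(C)C)c2c(c1O)C(=O)C[C@@H](c1ccccc1)O2 | target

Total step count: 7
Longest linear sequence: 4 steps (steps 1, 3, 4 and 7, from ester 1)

Steps most likely to fail

Step 7 (new method). The vinylogous-ester carbon C4a may be too weak a nucleophile for the first acylation, or ring closure may proceed through the C4 oxygen and not through C8. The fallback sets out from 8, removes the deactivating carbonyl for the annulation, uses only established reaction types and comes back at 14. Luche reduction (NaBH4, CeCl3·7H2O, MeOH, −40 °C) should give the allylic alcohol (2S)-6-(4-methylpent-3-en-1-yl)-2-phenyl-3,4-dihydro-2H-pyran-4-ol F1 (C4 epimers; the centre is removed later). Silylation (TBSCl, imidazole, DMF) should give tert-butyldimethyl{[(2S)-6-(4-methylpent-3-en-1-yl)-2-phenyl-3,4-dihydro-2H-pyran-4-yl]oxy}silane F2. F2 is a plain cyclic enol ether with C–H positions on both sides of the enol-ether carbon, the substrate class for which the malonyl dichloride annulation of enol ethers (Effenberger cyclisation) is established. Reaction with 11 (2,6-di-tert-butyl-4-methylpyridine, CH2Cl2, −20 °C → rt) should then give (2S)-4-[(tert-butyldimethylsilyl)oxy]-6-methoxy-8-(3-methylbut-2-en-1-yl)-2-phenylchromane-5,7-diol F3. TBAF buffered with AcOH (THF, 0 °C) should free (2S)-6-methoxy-8-(3-methylbut-2-en-1-yl)-2-phenylchromane-4,5,7-triol F4, and activated MnO2 (CH2Cl2, rt) should oxidise its benzylic alcohol to the ketone, which is 14.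

Step 6. The α-alkoxymalonic acid may decarboxylate during isolation or chlorination, and the dichloride may self-condense through ketene formation under the HCl that is released. The fallback sets out from 9 and comes back at 11 without ever forming the free diacid. KOH (2.0 equiv) in MeOH at rt cleaves both esters, and the salt dipotassium 2-methoxypropanedioate F5 is precipitated with Et2O and dried in vacuo. The suspended salt is then treated with oxalyl chloride (cat. DMF, Et2O, 0 °C), the classical salt method for acid chlorides, to give 11.

Step 4. The 1,5-enyne unit may cycloisomerise under π-acid catalysis, or the benzylic carbinol may dehydrate before ring closure. The fallback sets out from 7 and comes back at 8 without any metal or strong acid. Conjugate addition of Et2NH (EtOH, rt) to the ynone should give the enaminone (1S,4E)-5-(diethylamino)-1-hydroxy-9-methyl-1-phenyldeca-4,8-dien-3-one F6. Brief treatment with AcOH in toluene then lets the hydroxyl displace the amine by 6-endo addition–elimination to give 8, with the carbinol C–O bond again untouched.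

Further compounds
F1 | step 7 | (2S)-6-(4-methylpent-3-en-1-yl)-2-phenyl-3,4-dihydro-2H-pyran-4-ol (C4 epimers) | OC1C[C@@H](c2ccccc2)OC(CCC=C(C)C)=C1
F2 | step 7 | tert-butyldimethyl{[(2S)-6-(4-methylpent-3-en-1-yl)-2-phenyl-3,4-dihydro-2H-pyran-4-yl]oxy}silane (C4 epimers) | CC(C)(C)[Si](C)(C)OC1C[C@@H](c2ccccc2)OC(CCC=C(C)C)=C1
F3 | step 7 | (2S)-4-[(tert-butyldimethylsilyl)oxy]-6-methoxy-8-(3-methylbut-2-en-1-yl)-2-phenylchromane-5,7-diol (C4 epimers) | COc1c(O)c(CC=C(C)C)c2c(c1O)C(O[Si](C)(C)C(C)(C)C)C[C@@H](c1ccccc1)O2
F4 | step 7 | (2S)-6-methoxy-8-(3-methylbut-2-en-1-yl)-2-phenylchromane-4,5,7-triol (C4 epimers) | COc1c(O)c(CC=C(C)C)c2c(c1O)C(O)C[C@@H](c1ccccc1)O2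
F5 | step 6 | dipotassium 2-methoxypropanedioate | COC(C(=O)[O-])C(=O)[O-].[K+].[K+]
F6 | step 4 | (1S,4E)-5-(diethylamino)-1-hydroxy-9-methyl-1-phenyldeca-4,8-dien-3-one | O=C(C[C@H](O)c1ccccc1)/C=C(/N(CC)CC)CCC=C(C)C
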